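Ring B holds its two sp3 C–O carbons, C7 and C10, in a 1,4 relationship with C5–C6 between them, so an oxygen-bridged seven-membered ring is hidden in the target. Everything rests on unmasking it: a rhodium carbenoid at C10 is captured by the ortho-formyl oxygen (C7) and the resulting cyclic carbonyl ylide adds across the tethered C5=C6 vinyl group. One operation makes O–C10, C5–C10 and C6–C7, closes rings A and B and sets C5 and C10. The precursor is an achiral ortho-formyl aryl α-diazo ketone with a vinylmalonate at C4, carried as its di-tert-butyl ester so that one later acid treatment opens the bridge, lactonises and frees the α-carboxyl.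

Key step: step 11

Remark (numbering): icetexane numbering is used; C18 is the 4α-carbon, C19 the lactone carbonyl, C20 the ring-B carbon between C9 and C10; the target is (4S,5S,7R,10S).
Remark (assumption): electrophilic formylation of 12 is taken to occur at C5 (ortho to the 4-OMe, para to the 2-OMe), as with 1,2,4-trimethoxybenzene itself.
Remark (assumption): which enantiomer of the dirhodium catalyst gives the (5S,7S,10R) adduct must be found by experiment; the antipodal catalyst is used if the sense is opposite.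
Remark: the C20 carbinol centre of 26 and 27 is not controlled, is removed in step 15 and is drawn without configuration.

Step 1
Reactants: 1 di-tert-butyl malonate; 2 acetaldehyde
Product: 3 di-tert-butyl 2-ethylidenemalonate
Conditions: TiCl4, pyridine, THF, 0 °C → rt
Reagents that add atoms: none
Why: Knoevenagel condensation under pyridine-buffered titanium conditions, which run at 0 °C (suited to acetaldehyde) and should leave tert-butyl esters intact; excess aldehyde suppresses the Michael bis-adduct.

Step 2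
Reactants: 4 5-bromopentanoyl chloride
Product: 5 5-bromo-N-methoxy-N-methylpentanamide
Conditions: MeNH(OMe)·HCl, pyridine, CH2Cl2, 0 °C
Reagents that add atoms: N,O-dimethylhydroxylamine hydrochloride, CNOC.Cl
Why: Weinreb amide formation by N-acylation with an acid chloride; the primary bromide is inert at 0 °C.

Step 3
Reactants: 3 di-tert-butyl 2-ethylidenemalonate; 5 5-bromo-N-methoxy-N-methylpentanamide
Product: 7 di-tert-butyl 2-[5-(methoxy(methyl)amino)-5-oxopentyl]-2-vinylmalonate, via lithium dienolate 6 (not isolated)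
Conditions: LDA, THF/DMPU, −78 °C; then 5, NaI (cat.), −78 °C → rt
Reagents that add atoms: none
Why: Deconjugative α-alkylation of an alkylidenemalonate: γ-deprotonation gives the extended dienolate, which the primary halide alkylates at the α-carbon to give the quaternary vinylmalonate; the stabilised dienolate does not attack the Weinreb amide.

Step 4
Reactants: 8 1,2,4-trimethoxybenzene; 9 acetone
Product: 11 2-(2,3,6-trimethoxyphenyl)propan-2-ol, via 2,3,6-trimethoxyphenyllithium 10 (not isolated)
Conditions: n-BuLi, THF, 0 °C → rt; acetone, −78 °C → rt; aq. NH4Cl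
Reagents that add atoms: none
Why: Directed ortho-metalation at C3, the position flanked by two methoxy groups, followed by 1,2-addition to acetone.

Step 5
Reactants: 11 2-(2,3,6-trimethoxyphenyl)propan-2-ol
Product: 12 3-isopropyl-1,2,4-trimethoxybenzene
Conditions: Et3SiH, TFA, CH2Cl2, 0 °C → rt
Reagents that add atoms: none
Why: Ionic hydrogenation: the tertiary benzylic cation formed in TFA is reduced by hydride transfer from the silane.

Step 6
Reactants: 12 3-isopropyl-1,2,4-trimethoxybenzene
Product: 13 3-isopropyl-2,4,5-trimethoxybenzaldehyde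
Conditions: Cl2CHOMe, TiCl4, CH2Cl2, −78 → 0 °C; H2O
Reagents that add atoms: dichloromethyl methyl ether, COC(Cl)Cl; water, O
Why: Rieche formylation (electrophilic aromatic substitution) at the position ortho to the coplanar 4-methoxy and para to the 2-methoxy group; this places the future C7 carbon on C8.

Step 7
Reactants: 13 3-isopropyl-2,4,5-trimethoxybenzaldehyde
Product: 14 1-(dimethoxymethyl)-3-isopropyl-2,4,5-trimethoxybenzene
Conditions: HC(OMe)3, p-TsOH (cat.), MeOH, rt; Et3N quench
Reagents that add atoms: trimethyl orthoformate, COC(OC)OC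
Why: Acid-catalysed acetalisation driven by the orthoformate; the acetal shields the aldehyde from the bases of steps 8 and 9 and acts as an ortho-directing group.

Step 8
Reactants: 14 1-(dimethoxymethyl)-3-isopropyl-2,4,5-trimethoxybenzene; 7 di-tert-butyl 2-[5-(methoxy(methyl)amino)-5-oxopentyl]-2-vinylmalonate
Product: 16 di-tert-butyl 2-{5-[2-(dimethoxymethyl)-4-isopropyl-3,5,6-trimethoxyphenyl]-5-oxopentyl}-2-vinylmalonate, via ortho-lithiated acetal 15 (not isolated)
Conditions: n-BuLi, TMEDA, THF, −20 → 0 °C; then 7, −78 → 0 °C; aq. NH4Cl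
Reagents that add atoms: none
Why: Directed ortho-metalation at the only ring C–H left (between the acetal and a methoxy group), then Weinreb ketone synthesis; the chelated tetrahedral intermediate prevents over-addition and the hindered tert-butyl esters should not be attacked at −78 °C.

Step 9
Reactants: 16 di-tert-butyl 2-{5-[2-(dimethoxymethyl)-4-isopropyl-3,5,6-trimethoxyphenyl]-5-oxopentyl}-2-vinylmalonate
Product: 18 di-tert-butyl 2-{4-diazo-5-[2-(dimethoxymethyl)-4-isopropyl-3,5,6-trimethoxyphenyl]-5-oxopentyl}-2-vinylmalonate, via α-trifluoroacetyl ketone 17 (not isolated)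
Conditions: LiHMDS, THF, −78 °C; CF3CO2CH2CF3; then MsN3, Et3N, H2O, MeCN, rt
Reagents that add atoms: methanesulfonyl azide, CS(=O)(=O)N=[N+]=[N-]
Why: Detrifluoroacetylative (Regitz-type deacylative) diazo transfer: the enolate of the only enolisable position is C-trifluoroacetylated and the activated 1,3-diketone takes the diazo group from the sulfonyl azide with loss of the trifluoroacetyl group; the aldehyde is still masked, so the enolate cannot add to it.

Step 10
Reactants: 18 di-tert-butyl 2-{4-diazo-5-[2-(dimethoxymethyl)-4-isopropyl-3,5,6-trimethoxyphenyl]-5-oxopentyl}-2-vinylmalonate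
Product: 19 di-tert-butyl 2-[4-diazo-5-(2-formyl-4-isopropyl-3,5,6-trimethoxyphenyl)-5-oxopentyl]-2-vinylmalonate
Conditions: PPTS (cat.), acetone/H2O, 0 °C → rt
Reagents that add atoms: water, O
Why: Acetal hydrolysis under weakly acidic buffering; the dimethyl acetal of a 2,4-dialkoxybenzaldehyde should ionise much faster than the α-diazo ketone is protonated.

Step 11
Reactants: 19 di-tert-butyl 2-[4-diazo-5-(2-formyl-4-isopropyl-3,5,6-trimethoxyphenyl)-5-oxopentyl]-2-vinylmalonate
Product: 22 di-tert-butyl (5S,7S,10R)-7β,10β-epoxy-11,12,14-trimethoxy-20-oxoicetexa-8,11,13-triene-18,19-dioate (5α-H), via rhodium carbenoid 20 (not isolated), via carbonyl ylide 21 (not isolated)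
Conditions: Rh2(S-TCPTTL)4 (1 mol %), PhCF3, −20 °C, slow addition of 19
Reagents that add atoms: none
Why: Loss of N2 gives the rhodium carbenoid at C10, whose carbon is attacked by the lone pair of the ortho-formyl oxygen to form the six-membered carbonyl ylide (a 2-benzopyrylium-4-olate, new O–C10 bond), and this adds suprafacially to the tethered vinyl group. The closest known reaction type is the Rh(II)-catalysed carbonyl ylide formation and intramolecular 1,3-dipolar cycloaddition of ortho-carbonyl aryl diazo ketones, with asymmetric induction by chiral dirhodium carboxylates as known for 2-benzopyrylium-4-olates and for tethered ylides. Ring A closes through C5–C10 as a six-membered ring in a fused, chair-like mode set by the four-atom tether, and ring B closes through C6–C7 as the seven-membered carbocycle of an 8-oxabicyclo[3.2.1]octane, the tether length fixing the regiochemistry. C7 and C10 are joined by the oxygen bridge and are therefore cis; C5 is set relative to C10 by the exo tether geometry (H5 anti to the bridge), the only one a chair-like four-atom tether allows; the absolute sense comes from the chiral catalyst, which stays associated with the ylide and tells its enantiotopic faces apart. The step needs ylide formation to outrun 1,2-hydride shift from C1–H, which the proximity of the formyl oxygen, the bulky electron-poor carboxylate ligands and the low temperature should secure.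

Step 12
Reactants: 22 di-tert-butyl (5S,7S,10R)-7β,10β-epoxy-11,12,14-trimethoxy-20-oxoicetexa-8,11,13-triene-18,19-dioate
Product: 25 7α-acetoxy-11,12,14-trimethoxy-20-oxoicetexa-8,11,13-trien-19,10β-olid-18-oic acid, via bridged diacid 23 (not isolated), via hydroxy diacid acetate 24 (not isolated)
Conditions: BF3·OEt2, AcOH/CH2Cl2, 0 °C → rt
Reagents that add atoms: acetic acid, CC(=O)O
Why: Lewis-acid acetolysis of a benzylic bridged ether: BF3 cleaves the tert-butyl esters and activates the bridge oxygen, the C7–O bond ionises with help from the ortho and para methoxy groups, and acetic acid should enter on the α face (anti to the departing oxygen, giving the pseudo-axial acetate free of peri strain with the C14 methoxy); the freed 10β-hydroxyl lactonises onto the 1,3-diaxial β-carboxyl, the only one in reach, which sets C4 and leaves the α-carboxyl free.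

Step 13
Reactants: 25 7α-acetoxy-11,12,14-trimethoxy-20-oxoicetexa-8,11,13-trien-19,10β-olid-18-oic acid
Product: 26 7α-acetoxy-18,20-dihydroxy-11,12,14-trimethoxyicetexa-8,11,13-trien-19,10β-olide (C20 epimers)
Conditions: BH3·SMe2, THF, 0 °C → rt; MeOH
Reagents that add atoms: none
Why: Chemoselective borane reduction: carboxylic acids (via acyloxyboranes) and ketones react far faster than lactones or acetates, so C18 becomes a primary carbinol and C20 a benzylic carbinol of uncontrolled and irrelevant configuration, without alkoxide intermediates that could move acyl groups.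

Step 14
Reactants: 26 7α-acetoxy-18,20-dihydroxy-11,12,14-trimethoxyicetexa-8,11,13-trien-19,10β-olide
Product: 27 18,20-bis-O-(imidazol-1-ylthiocarbonyl) derivative of 26
Conditions: TCDI, DMAP, ClCH2CH2Cl, 70 °C
Reagents that add atoms: 1,1'-thiocarbonyldiimidazole, S=C(n1ccnc1)n1ccnc1
Why: Thiocarbonylation of both alcohols under neutral conditions (first half of the Barton–McCombie deoxygenation), which spares the acetate and the lactone.

Step 15
Reactants: 27 18,20-bis-O-(imidazol-1-ylthiocarbonyl) derivative of 26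
Product: 28 7α-acetoxy-11,12,14-trimethoxyicetexa-8,11,13-trien-19,10β-olide
Conditions: Bu3SnH, AIBN, toluene, 110 °C
Reagents that add atoms: none
Why: Barton–McCombie radical deoxygenation: stannyl radical addition to each thiocarbonyl and β-scission give the benzylic C20 and primary C18 radicals, which take hydrogen from the stannane, so C20 becomes CH2 and C18 the 4α-methyl while acetate, lactone and aryl ethers are inert.

Step 16
Reactants: 28 7α-acetoxy-11,12,14-trimethoxyicetexa-8,11,13-trien-19,10β-olide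
Product: 29 7α-acetoxy-12-methoxy-11,14-dioxoicetexa-8,12-dien-19,10β-olide
Conditions: CAN, MeCN/H2O, 0 °C
Reagents that add atoms: water, O
Why: Oxidative demethylation of the para-dimethoxyarene (C11/C14) by cerium(IV) to the para-quinone with the C12 methyl ether kept as a vinylogous ester; the reaction is fast at 0 °C, so the benzylic acetate meets the acidic medium only briefly.

Step 17
Reactants: 29 7α-acetoxy-12-methoxy-11,14-dioxoicetexa-8,12-dien-19,10β-olide
Product: 30 7α-acetoxy-6,7-dihydroicetexone
Conditions: LiCl, DMF, 80 °C; 1 M HCl work-up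
Reagents that add atoms: none
Why: Krapcho-type SN2 demethylation by chloride of a methoxyquinone, a vinylogous methyl ester whose leaving group is the acidic hydroxyquinone anion; the neutral conditions should spare the secondary acetate and the tertiary-alkyl lactone.

Compound list
1 | di-tert-butyl malonate | CC(C)(C)OC(=O)CC(=O)OC(C)(C)C | starting material
2 | acetaldehyde | CC=O | starting material
3 | di-tert-butyl 2-ethylidenemalonate | CC=C(C(=O)OC(C)(C)C)C(=O)OC(C)(C)C | intermediate
4 | 5-bromopentanoyl chloride | O=C(Cl)CCCCBr | starting material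
5 | 5-bromo-N-methoxy-N-methylpentanamide | CON(C)C(=O)CCCCBr | intermediate
6 | lithium dienolate of 3 (not isolated) | [Li+].[O-]C(OC(C)(C)C)=C(C=C)C(=O)OC(C)(C)C | intermediate
7 | di-tert-butyl 2-[5-(methoxy(methyl)amino)-5-oxopentyl]-2-vinylmalonate | C=CC(CCCCC(=O)N(C)OC)(C(=O)OC(C)(C)C)C(=O)OC(C)(C)C | intermediate
8 | 1,2,4-trimethoxybenzene | COc1ccc(OC)c(OC)c1 | starting material
9 | acetone | CC(C)=O | starting material
10 | 2,3,6-trimethoxyphenyllithium (not isolated) | [Li]c1c(OC)ccc(OC)c1OC | intermediate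
11 | 2-(2,3,6-trimethoxyphenyl)propan-2-ol | CC(C)(O)c1c(OC)ccc(OC)c1OC | intermediate
12 | 3-isopropyl-1,2,4-trimethoxybenzene | CC(C)c1c(OC)ccc(OC)c1OC | intermediate
13 | 3-isopropyl-2,4,5-trimethoxybenzaldehyde | O=Cc1cc(OC)c(OC)c(C(C)C)c1OC | intermediate
14 | 1-(dimethoxymethyl)-3-isopropyl-2,4,5-trimethoxybenzene | COC(OC)c1cc(OC)c(OC)c(C(C)C)c1OC | intermediate
15 | [2-(dimethoxymethyl)-4-isopropyl-3,5,6-trimethoxyphenyl]lithium (not isolated) | [Li]c1c(C(OC)OC)c(OC)c(C(C)C)c(OC)c1OC | intermediate
16 | di-tert-butyl 2-{5-[2-(dimethoxymethyl)-4-isopropyl-3,5,6-trimethoxyphenyl]-5-oxopentyl}-2-vinylmalonate | C=CC(CCCCC(=O)c1c(C(OC)OC)c(OC)c(C(C)C)c(OC)c1OC)(C(=O)OC(C)(C)C)C(=O)OC(C)(C)C | intermediate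
17 | α-trifluoroacetyl derivative of 16 at C10 (not isolated) | C=CC(CCCC(C(=O)C(F)(F)F)C(=O)c1c(C(OC)OC)c(OC)c(C(C)C)c(OC)c1OC)(C(=O)OC(C)(C)C)C(=O)OC(C)(C)C | intermediate
18 | diazo ketone acetal | C=CC(CCCC(=[N+]=[N-])C(=O)c1c(C(OC)OC)c(OC)c(C(C)C)c(OC)c1OC)(C(=O)OC(C)(C)C)C(=O)OC(C)(C)C | intermediate
19 | ortho-formyl aryl α-diazo ketone (key-step precursor, achiral) | C=CC(CCCC(=[N+]=[N-])C(=O)c1c(C=O)c(OC)c(C(C)C)c(OC)c1OC)(C(=O)OC(C)(C)C)C(=O)OC(C)(C)C | intermediate
20 | rhodium carbenoid at C10 (dirhodium tetracarboxylate drawn as Rh; not isolated) | C=CC(CCCC(=[Rh])C(=O)c1c(C=O)c(OC)c(C(C)C)c(OC)c1OC)(C(=O)OC(C)(C)C)C(=O)OC(C)(C)C | intermediate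
21 | carbonyl ylide, 3-substituted 2-benzopyrylium-4-olate (not isolated) | C=CC(CCCC1=C([O-])c2c(OC)c(OC)c(C(C)C)c(OC)c2C=[O+]1)(C(=O)OC(C)(C)C)C(=O)OC(C)(C)C | intermediate
22 | (5S,7S,10R) cycloadduct: 7β,10β-epoxy-20-oxo diester, 5α-H | O1[C@H]2C[C@@H]3[C@]1(CCCC3(C(=O)OC(C)(C)C)C(=O)OC(C)(C)C)C(=O)c1c2c(OC)c(C(C)C)c(OC)c1OC | intermediate
23 | bridged diacid, 7β,10β-epoxy-20-oxo-18,19-dioic acid (not isolated) | O1[C@H]2C[C@@H]3[C@]1(CCCC3(C(=O)O)C(=O)O)C(=O)c1c2c(OC)c(C(C)C)c(OC)c1OC | intermediate
24 | 7α-acetoxy-10β-hydroxy-20-oxo-18,19-dioic acid (not isolated) | CC(=O)O[C@@H]1C[C@@H]2[C@](O)(CCCC2(C(=O)O)C(=O)O)C(=O)c2c1c(OC)c(C(C)C)c(OC)c2OC | intermediate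
25 | 7α-acetoxy-11,12,14-trimethoxy-20-oxoicetexa-8,11,13-trien-19,10β-olid-18-oic acid | CC(=O)O[C@@H]1C[C@@H]2[C@]3(CCC[C@]2(C(=O)O)C(=O)O3)C(=O)c2c1c(OC)c(C(C)C)c(OC)c2OC | intermediate
26 | 7α-acetoxy-18,20-dihydroxy-11,12,14-trimethoxyicetexa-8,11,13-trien-19,10β-olide (C20 epimers) | CC(=O)O[C@@H]1C[C@@H]2[C@]3(CCC[C@]2(CO)C(=O)O3)C(O)c2c1c(OC)c(C(C)C)c(OC)c2OC | intermediate
27 | 18,20-bis-O-(imidazol-1-ylthiocarbonyl) derivative of 26 (C20 epimers) | CC(=O)O[C@@H]1C[C@@H]2[C@]3(CCC[C@]2(COC(=S)n4ccnc4)C(=O)O3)C(OC(=S)n5ccnc5)c6c1c(OC)c(C(C)C)c(OC)c6OC | intermediate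
28 | 7α-acetoxy-11,12,14-trimethoxyicetexa-8,11,13-trien-19,10β-olide | CC(=O)O[C@@H]1C[C@@H]2[C@]3(CCC[C@]2(C)C(=O)O3)Cc2c1c(OC)c(C(C)C)c(OC)c2OC | intermediate
29 | 12-O-methyl ether of the target (12-methoxy-11,14-quinone) | CC(=O)O[C@@H]1C[C@@H]2[C@]3(CCC[C@]2(C)C(=O)O3)CC2=C1C(=O)C(C(C)C)=C(OC)C2=O | intermediate
30 | 7α-acetoxy-6,7-dihydroicetexone, (4S,5S,7R,10S) | CC(=O)O[C@@H]1C[C@@H]2[C@]3(CCC[C@]2(C)C(=O)O3)CC2=C1C(=O)C(C(C)C)=C(O)C2=O | target

Total steps: 17. Longest linear sequence: 14 (steps 4–17, from 8).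

Steps most likely to fail

1. Step 11. The carbenoid may undergo 1,2-hydride migration from C1 faster than the formyl oxygen captures it, and the catalyst may discriminate the two faces of the ylide poorly. The fallback sets out from 16 and comes back at 25; it generates the same ylide without a metal carbene and obtains the enantiomer by resolution. The potassium enolate of 16 is hydroxylated at C10 with 2-(phenylsulfonyl)-3-phenyloxaziridine to give the α-hydroxy ketone F1. Mild acid hydrolysis of the acetal lets the hydroxyl close onto the freed aldehyde to give the lactol F2, which is acetylated (Ac2O, DMAP) to the 1-acetoxyisochromanone F3. DBU in MeCN at 60 °C eliminates acetic acid to form ylide 21 (base-induced oxidopyrylium generation), which adds to the vinyl group to give the racemic cycloadduct F4. The conditions of step 12 give the racemic keto lactone acid F5, which is resolved by crystallisation as the 1-phenylethylammonium salt F6 (with the amine as a single enantiomer, the one whose salt with 25 crystallises). Acidification returns 25.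

2. Step 12. The benzylic cation may be captured without facial control, or lose H6 to the C6=C7 styrene. The fallback sets out from 22 and comes back at 28; C7 is fixed by a reagent-controlled ketone reduction and not by the acetolysis. 22 is taken through steps 12 to 15 whatever the outcome at C7. The 7β-acetate F7 (alone or mixed with 28) is methanolysed with K2CO3 in MeOH to the 7β-alcohol F8, and Dess–Martin oxidation converges the material on the 7-ketone F9. Corey–Bakshi–Shibata reduction with the (S)-methyl oxazaborolidine and BH3·SMe2 at −20 °C should deliver hydride to the β face of this aryl ketone to give the 7α-alcohol F10 (7R). Ac2O, DMAP and pyridine then give 28.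

3. Step 10. While the acetal is hydrolysed, the diazo carbon may be protonated with loss of nitrogen, or may add to the freed aldehyde. The fallback sets out from 16 and comes back at 19; the acid treatment is moved in front of the diazo transfer and the aldehyde is unveiled by a neutral oxidation. Hydrolysis of 16 (PPTS, aqueous acetone) gives the keto aldehyde F11. NaBH4 at −78 °C reduces only the aldehyde to the hydroxymethyl ketone F12 (in equilibrium with its cyclic hemiketal), and TBSCl with imidazole gives the silyl ether F13. The diazo transfer of step 9 gives the diazo ketone silyl ether F14, and acetic acid-buffered TBAF gives the diazo keto alcohol F15. Activated MnO2 in CH2Cl2 oxidises the benzylic alcohol to 19.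

Further compounds
F1 | step 11 | α-hydroxy ketone acetal (C10 carbinol of 16, racemic) | C=CC(CCCC(O)C(=O)c1c(C(OC)OC)c(OC)c(C(C)C)c(OC)c1OC)(C(=O)OC(C)(C)C)C(=O)OC(C)(C)C
F2 | step 11 | lactol, 1-hydroxy-3-alkylisochroman-4-one (diastereomers) | OC1OC(CCCC(C=C)(C(=O)OC(C)(C)C)C(=O)OC(C)(C)C)C(=O)c2c(OC)c(OC)c(C(C)C)c(OC)c12
F3 | step 11 | 1-acetoxy-3-alkylisochroman-4-one (diastereomers) | CC(=O)OC1OC(CCCC(C=C)(C(=O)OC(C)(C)C)C(=O)OC(C)(C)C)C(=O)c2c(OC)c(OC)c(C(C)C)c(OC)c12
F4 | step 11 | racemic cycloadduct (22 and its enantiomer) | O1[C@H]2C[C@@H]3[C@]1(CCCC3(C(=O)OC(C)(C)C)C(=O)OC(C)(C)C)C(=O)c1c2c(OC)c(C(C)C)c(OC)c1OC.O1[C@@H]2C[C@H]3[C@@]1(CCCC3(C(=O)OC(C)(C)C)C(=O)OC(C)(C)C)C(=O)c1c2c(OC)c(C(C)C)c(OC)c1OC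
F5 | step 11 | racemic keto lactone acid (25 and its enantiomer) | CC(=O)O[C@@H]1C[C@@H]2[C@]3(CCC[C@]2(C(=O)O)C(=O)O3)C(=O)c2c1c(OC)c(C(C)C)c(OC)c2OC.CC(=O)O[C@H]1C[C@H]2[C@@]3(CCC[C@@]2(C(=O)O)C(=O)O3)C(=O)c2c1c(OC)c(C(C)C)c(OC)c2OC
F6 | step 11 | 1-phenylethylammonium salt of 25 (one enantiomer of the amine, drawn without configuration) | CC([NH3+])c1ccccc1.CC(=O)O[C@@H]1C[C@@H]2[C@]3(CCC[C@]2(C(=O)[O-])C(=O)O3)C(=O)c2c1c(OC)c(C(C)C)c(OC)c2OC
F7 | step 12 | 7β-acetate (C7 epimer of 28) | CC(=O)O[C@H]1C[C@@H]2[C@]3(CCC[C@]2(C)C(=O)O3)Cc2c1c(OC)c(C(C)C)c(OC)c2OC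
F8 | step 12 | 7β-hydroxy-11,12,14-trimethoxyicetexa-8,11,13-trien-19,10β-olide | O[C@H]1C[C@@H]2[C@]3(CCC[C@]2(C)C(=O)O3)Cc2c1c(OC)c(C(C)C)c(OC)c2OC
F9 | step 12 | 7-oxo-11,12,14-trimethoxyicetexa-8,11,13-trien-19,10β-olide | O=C1C[C@@H]2[C@]3(CCC[C@]2(C)C(=O)O3)Cc2c1c(OC)c(C(C)C)c(OC)c2OC
F10 | step 12 | 7α-hydroxy-11,12,14-trimethoxyicetexa-8,11,13-trien-19,10β-olide | O[C@@H]1C[C@@H]2[C@]3(CCC[C@]2(C)C(=O)O3)Cc2c1c(OC)c(C(C)C)c(OC)c2OC
F11 | step 10 | keto aldehyde (16 with the acetal hydrolysed) | C=CC(CCCCC(=O)c1c(C=O)c(OC)c(C(C)C)c(OC)c1OC)(C(=O)OC(C)(C)C)C(=O)OC(C)(C)C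
F12 | step 10 | hydroxymethyl ketone | C=CC(CCCCC(=O)c1c(CO)c(OC)c(C(C)C)c(OC)c1OC)(C(=O)OC(C)(C)C)C(=O)OC(C)(C)C
F13 | step 10 | tert-butyldimethylsilyl ether of F12 | C=CC(CCCCC(=O)c1c(CO[Si](C)(C)C(C)(C)C)c(OC)c(C(C)C)c(OC)c1OC)(C(=O)OC(C)(C)C)C(=O)OC(C)(C)C
F14 | step 10 | diazo ketone silyl ether | C=CC(CCCC(=[N+]=[N-])C(=O)c1c(CO[Si](C)(C)C(C)(C)C)c(OC)c(C(C)C)c(OC)c1OC)(C(=O)OC(C)(C)C)C(=O)OC(C)(C)C
F15 | step 10 | diazo keto alcohol | C=CC(CCCC(=[N+]=[N-])C(=O)c1c(CO)c(OC)c(C(C)C)c(OC)c1OC)(C(=O)OC(C)(C)C)C(=O)OC(C)(C)C
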